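## Structural features

The target is a bicyclic bromo-diterpenoid ether: a cyclohexane (ring A, C8–C13) is fused across C8–C13 to a ten-membered oxacycle (ring B: O, C1–C8, C13), and the ring oxygen joins two fully substituted carbons, C13 and C1. Ring A holds three dependent stereocentres: C8 (H and the C7 chain), C13 (axial CH3, equatorial O, trans to the C7 chain) and C10 (equatorial Br beside the C9 gem-dimethyl carbon, cis to the C7 chain). Ring B holds C1 (CH3, vinyl, O; R) and the trans-epoxide C4/C5 (S,S), the oxide of an E-trisubstituted olefin with its methyl on C5. Fragile groups are the tertiary allylic ether at C1, the epoxide, the vinyl group (it competes in any hydroboration or metathesis) and the neopentyl bromide, which is inert once equatorial but hard to install without elimination or methyl migration. The real difficulties are the ether between two quaternary carbons, an E-olefin inside a ten-membered ring, and a C10 bromide made without bromonium-triggered cation chemistry. The key step uses the pattern of ring A: C13 (CH3 plus one carbon that can later leave) beside C8 (H plus chain), with C9 methylated and C10 oxygenated, is the footprint of a 2-silyloxy-3-methyl-1,3-diene and methacrolein. One correction governs the plan: C13 is re-made later, so the C8 configuration survives only through the exo/endo relation of the cycloadduct, which therefore must be a single diastereomer series before C13 is flattened.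

## Logic of the disconnections

32 to 31. Bonds cut: C4–O and C5–O of the oxirane. The epoxide is the most sensitive group, so it is made last. Gain: two stereocentres reduce to one olefin geometry. Demand: oxygen must reach one face of C4=C5 only, and the trisubstituted, not the vinyl, double bond.

31 to 28 (through 30 and 29). Bond cut: the C=C of the C1 vinyl group, taken back to formyl, hydroxymethyl and its silyl ether. Reason: a free vinyl at C1 would be a second site for the boron hydride in the ring closure. Gain: the cyclization substrate holds exactly one monosubstituted alkene. Demand: methylenation of a hindered aldehyde without harm to the C10 bromide; the aldehyde is quaternary and cannot epimerize.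

28 to 26 (through 27). Bond cut: C3–C4, opening ring B. Reason: an sp3–sp2 bond beside the olefin lets the E geometry be fixed in the open chain and not left to the ring closure. Gain: the ten-membered ring becomes a chain with an iodoalkene at one end and a vinyl group at the other. Demand: hydroboration at the vinyl group only, ring closure faster than dimerization, and an inert C10–Br bond.

26 to 24 to 23 to 22 to 21. Bonds cut: C4–I and C5–CH3 (26 to 24), C5–C6 (24 to 23), then the C6–I and C6–O-acyl interchanges. Reason: syn-carbometalation of a terminal alkyne is the most dependable source of an E-trisubstituted iodoalkene with the methyl on C5. Gain: the C8 side chain shrinks to the two-carbon ester arm that the diene brings. Demand: basic and Lewis acidic reagents must spare the tertiary allylic ether and the bromide.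

21 to 20 to 19. Bonds cut: C10–Br (back to the axial C10–OH, with inversion) and C10–H (back to the ketone). Reason: an equatorial neopentyl bromide is best reached by backside displacement of the axial alcohol, which a bulky hydride provides. It is placed after the ether so that the acid function is gone and the ring is biased. Gain: C10 is traced to the ketone masked in the cycloadduct. Demand: substitution must outrun elimination and methyl migration.

19 to 15 and 18. Bond cut: C13–O. Reason: it is the only bond that separates ring A from the C1 unit, and the carboxyl on C13 (the former formyl carbon) is the leaving group. Gain: two halves of similar size, and the C13 configuration of the cycloadduct need not be carried. Demand: a hindered tertiary alcohol must capture the C13 cation before proton loss, on the face anti to the axial C9 methyl; 15 must be diastereomerically pure.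

18 to 17 to 16. Bonds cut: the terminal vinyl carbon of 18 (back to the epoxide CH2) and O–Si. Reason: C1 is bought as one enantiomer with oxygen already on the quaternary carbon. Gain: a commercial epoxy alcohol. Demand: no C–O bond at C1 is ever broken.

15 to 14 to 13 to 12 to 11. Bonds cut: the ester O–N link, the oxidation level at the C13 carbon, and one C9–CH3 bond (through the cyclopropane of 12). Reason: the enol ether is the regiodefined handle that puts the second methyl on C9 and unmasks the C10 ketone. Gain: return to the cycloadduct. Demand: the carbenoid must add to the enol ether and not to the aldehyde.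

11 to 9 and 10. Bonds cut: C8–C13 and C11–C12. Reason: one cycloaddition builds ring A, fixes its regiochemistry and sets C8 and C13. Gain: two achiral components. Demand: regiocontrol, enal-face control and a single exo/endo series.

9 to 7, 7 to 3 and 6, 3 to 2 to 1, 6 to 4. Bonds cut: O–Si, the C8=C9 double bond (olefination), the ester and oxidation-level changes of the three-carbon diol, and the P–C bond of the ylide. Gain: three bulk chemicals. Demand: E geometry in 7 and kinetic enolization at the methyl group of 7.

## Other disconnections considered

Alternative 1: The cut is C6–C7, between the two ten-carbon halves. In the forward step an α-sulfonyl carbanion at C7, formed with KN(SiMe3)2 at high dilution, would displace a primary allylic chloride at C6 and close ring B to A2 (either C7 epimer). The sulfone would then be removed reductively and the C10 pivalate exchanged for bromide at the end.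
- In its favour: the terpene alcohol A1 would supply C1 to C6, the C1 configuration, the vinyl group and, after allylic oxidation of its E-methyl group, the E-olefin, so none of its carbons is discarded. Alkylation of stabilized carbanions by allylic halides is among the best-documented routes to ten-membered terpenoid rings.
- Against it here: the C13–O–C1 ether must still be made between two tertiary centres, now with a partner whose trisubstituted olefin or allylic chloride can itself trap a C13 cation. Reductive desulfonylation excludes an early bromide, so the delicate neopentyl substitution is deferred to a late intermediate holding the allylic ether.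
- Comparison: in carbon economy of ring B this alternative is better than the chosen plan, which builds C4, C5 and the C5 methyl from acetylide and Me3Al and rebuilds the vinyl group. In olefin control the two are equal. Mechanistically a carbanion SN2 closure is at least as dependable at this ring size as a palladium-mediated coupling. It needs an enantioselective ring A with a one-carbon arm at C8, which a cycloaddition like step 6 could also supply. It pays with sulfone installation and removal and a last-stage bromination, so the step count would be similar.

Alternative 2: The cut is C4=C5. In the forward step the second-generation Grubbs catalyst would join a prenyl-type olefin at C4 with an isopropenyl group on C5, extruding the gem-dimethyl terminus as a volatile alkene, and give A3 with the Z-olefin. The trans-epoxide would then come from syn-dihydroxylation, sulfonylation of the C4 hydroxyl and displacement by the C5 oxygen.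
- In its favour: A1 again supplies C1 to C4 and is cheap enough to be used in large excess in the ether-forming step. The ruthenium carbene tolerates bromide and ether, and no stoichiometric organometallic reagent is needed.
- Against it here: both olefins are hindered and the product is a trisubstituted olefin in a ten-membered ring, so closure is expected to be slow. The geometry obtained is the wrong one for direct epoxidation, and the three-step correction stakes C4 and C5 on the face selectivity of a dihydroxylation. The C1 vinyl group must be masked as a silyloxyethyl arm, since it would otherwise close a five-membered ring with the prenyl olefin, and regenerated by selenoxide elimination.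
- Comparison: it is the equal of the chosen plan for ring A and the ether, since it could start from the same cycloadduct 11. It is better in reagent simplicity and in the use of the chiral pool. It is weaker in stereocontrol of ring B, where the chosen plan fixes the E geometry by syn-carbometalation before closure and needs one step to the epoxide, and it would cost about four more steps.

Alternative 3: The cut is C3–C4. In the forward step 9-borabicyclo[3.3.1]nonane would add to the only vinyl group on C1, and the primary alkylborane would couple within the molecule with the E-iodoalkene at C4 under PdCl2(dppf), AsPh3 and Cs2CO3 to give A4.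
- In its favour: the E geometry is preset, the hydroboration is chemoselective, the C1 unit is small (which helps the hindered etherification), and this coupling is a recognized way to close strained rings that hold E-trisubstituted olefins.
- Against it here: the vinyl group of the target has to travel as a silyloxymethyl arm and be rebuilt in three steps, C1 does not come from the terpene pool, and at medium ring size oligomerization competes with reductive elimination. As a leading disconnection it also leaves open how ring A, with C8, C10, C13 and the bromide, is obtained.
- Comparison: on ring B this alternative is the equal of the chosen plan by construction, because the chosen route adopts the same closure in step 20 (28 is the tert-butyldiphenylsilyl analogue of A4). The difference lies in which step carries the strategy: the cycloaddition settles ring A, its regiochemistry and the masked C10 ketone in one event, and the coupling then serves as the closing move.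

Key step: step 6

Assumption (chemistry): the sense of induction of the oxazaborolidinium catalyst is taken from its accepted model for 2-substituted acroleins and written for the (S)-diphenylprolinol-derived catalyst. Because C13 is re-made in step 13, the catalyst antipode is exchanged if the major cycloadduct carries the wrong C8 configuration.

## Steps

Step 1
Reactants: 1 propane-1,3-diol
Product: 2 3-hydroxypropyl pivalate
Conditions: t-BuCOCl (0.33 equiv), pyridine, CH2Cl2, 0 °C to rt
Reagents that add atoms: pivaloyl chloride, CC(C)(C)C(=O)Cl
Why: Acylation of a symmetrical diol used in threefold excess should stop at the mono-ester. The pivalate has no α-hydrogen (it survives the amide base of step 5), resists hydride at low temperature, and its oxygen is too electron-poor to trap the C13 cation of step 13.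

Step 2
Reactants: 2 3-hydroxypropyl pivalate
Product: 3 3-oxopropyl pivalate
Conditions: 2,2,6,6-tetramethylpiperidin-1-oxyl (0.1 equiv), PhI(OAc)2, CH2Cl2, rt
Reagents that add atoms: none
Why: Oxoammonium-mediated oxidation of the primary alcohol stops at the aldehyde, and the neutral medium avoids β-elimination of pivalic acid from the β-acyloxy aldehyde.

Step 3
Reactants: 4 3-chlorobutan-2-one
Product: 6 3-(triphenylphosphoranylidene)butan-2-one, via phosphonium chloride 5 (not isolated)
Conditions: PPh3, toluene, 100 °C; then NaOH (aq.), CH2Cl2, rt
Reagents that add atoms: triphenylphosphine, c1ccc(cc1)P(c1ccccc1)c1ccccc1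
Why: SN2 quaternization of the α-chloro ketone followed by deprotonation gives the acyl-stabilized ylide (Wittig reagent formation); the stereocentre of 4 is lost, so the racemate serves.

Step 4
Reactants: 3 3-oxopropyl pivalate; 6 3-(triphenylphosphoranylidene)butan-2-one
Product: 7 (E)-4-methyl-5-oxohex-3-en-1-yl pivalate
Conditions: toluene, 80 °C
Reagents that add atoms: none
Why: Wittig olefination with a stabilized, α-branched ylide is under thermodynamic control and should give the (E)-trisubstituted enone, which fixes the diene geometry used in step 6.

Step 5
Reactants: 7 (E)-4-methyl-5-oxohex-3-en-1-yl pivalate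
Product: 9 (E)-5-(tert-butyldimethylsilyloxy)-4-methylhexa-3,5-dien-1-yl pivalate, via lithium dienolate 8 (not isolated)
Conditions: LiN(i-Pr)2, THF, −78 °C; then t-BuMe2SiOSO2CF3, −78 °C
Reagents that add atoms: tert-butyldimethylsilyl trifluoromethanesulfonate, CC(C)(C)[Si](C)(C)OS(=O)(=O)C(F)(F)F
Why: Kinetic deprotonation at the methyl group of the methyl ketone gives the cross-conjugated enolate, and O-silylation gives the 2-silyloxy-1,3-diene; the (E)-olefin and the pivalate are untouched.

Step 6
Reactants: 9 (E)-5-(tert-butyldimethylsilyloxy)-4-methylhexa-3,5-dien-1-yl pivalate; 10 methacrolein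
Product: 11 exo cycloadduct 2-[(1S,6S)-3-(tert-butyldimethylsilyloxy)-6-formyl-2,6-dimethylcyclohex-2-en-1-yl]ethyl pivalate
Conditions: (S)-1-(2-methylphenyl)-3,3-diphenyltetrahydro-1H,3H-pyrrolo[1,2-c][1,3,2]oxazaborole (0.20 equiv), HN(SO2CF3)2 (0.17 equiv), CH2Cl2, −78 °C
Reagents that add atoms: none
Why: The boron of the N-protonated oxazaborolidine binds the formyl oxygen of 10, lowers its LUMO, and the diene adds in a concerted but asynchronous [4+2] cycloaddition in which the silyloxy-activated terminus C11 bonds to the β-carbon C12 ahead of C8–C13. The closest known reaction type is the oxazaborolidinium-catalysed Diels–Alder reaction of 2-silyloxy-1,3-dienes with 2-substituted acroleins, including 3-methyl-4-alkyl dienes of this kind. Ring A closes by the cycloaddition itself: both new σ-bonds form suprafacially in one six-membered transition state and leave the C9=C10 enol ether. C13 is controlled by the catalyst, which shields one face of the bound s-trans enal; C8 is controlled by the (E)-geometry of the diene together with the formyl-exo (methyl-endo) topology usual for 2-substituted acroleins, so that the C7 chain ends trans to the formyl group. Regiocontrol is needed and is doubly secured, because the 2-silyloxy group and the alkyl substituent at C8 both direct C11 to the β-carbon. Exo/endo control is needed as well: for a given enal face the endo adduct has the opposite configuration at C8, so after C13 is flattened in step 13 it would belong to the enantiomeric series, and the minor isomer is therefore removed at acid 14. A slight excess of the oxazaborolidine over the acid keeps free HN(SO2CF3)2 from protodesilylating 9.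

Step 7
Reactants: 11 exo cycloadduct
Product: 12 siloxycyclopropane aldehyde (11 with a CH2 bridge across C9–C10 on the face opposite to the C8 chain)
Conditions: Et2Zn (2 equiv), CH2I2 (4 equiv), CH2Cl2, 0 °C
Reagents that add atoms: diiodomethane, ICI
Why: Simmons–Smith cyclopropanation (Furukawa reagent): the electrophilic zinc carbenoid adds to the electron-rich tetrasubstituted enol ether, and either face serves because C9 ends as C(CH3)2. With two CH2I2 per zinc no ethylzinc remains to add to the hindered, non-enolizable aldehyde.

Step 8
Reactants: 12 siloxycyclopropane aldehyde
Product: 13 keto aldehyde 2-[(1R,6S)-6-formyl-2,2,6-trimethyl-3-oxocyclohexyl]ethyl pivalate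
Conditions: HCl (2 M aq.), THF, rt to 40 °C
Reagents that add atoms: none
Why: Acid opens the siloxycyclopropane (a masked cyclopropanol) at the external C10–CH2 bond with protonation of the methylene carbon, the known route from an enol ether to the α-methyl ketone. This delivers the C9 gem-dimethyl group and the C10 ketone regiospecifically.

Step 9
Reactants: 13 keto aldehyde
Product: 14 keto acid (1S,2S)-1,3,3-trimethyl-4-oxo-2-[2-(pivaloyloxy)ethyl]cyclohexane-1-carboxylic acid
Conditions: NaClO2, NaH2PO4, 2-methylbut-2-ene, t-BuOH/H2O, rt
Reagents that add atoms: sodium chlorite, [Na+].[O-]Cl=O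
Why: Pinnick oxidation converts the aldehyde to the acid without touching ketone or ester. The acid is the stage at which the endo-derived diastereomer is to be removed by recrystallization.

Step 10
Reactants: 14 keto acid
Product: 15 1,3-dioxoisoindolin-2-yl ester of 14
Conditions: N-hydroxyphthalimide, i-PrN=C=N-i-Pr, 4-(dimethylamino)pyridine (0.1 equiv), CH2Cl2, rt
Reagents that add atoms: N-hydroxyphthalimide, O=C1c2ccccc2C(=O)N1O
Why: Carbodiimide (Steglich-type) esterification gives the redox-active ester; the method is routine for α-quaternary acids.

Step 11
Reactants: 16 (S)-2-methylglycidol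
Product: 17 (R)-tert-butyl[(2-methyloxiran-2-yl)methoxy]diphenylsilane
Conditions: t-BuPh2SiCl, imidazole, DMF, 0 °C to rt
Reagents that add atoms: tert-butyl(chloro)diphenylsilane, CC(C)(C)[Si](Cl)(c1ccccc1)c1ccccc1
Why: Silylation of the primary alcohol; the robust tert-butyldiphenylsilyl ether is chosen to last through steps 12 to 20. The descriptor changes from S to R only through the priority of the silyloxymethyl arm.

Step 12
Reactants: 17 (R)-tert-butyl[(2-methyloxiran-2-yl)methoxy]diphenylsilane
Product: 18 (R)-1-(tert-butyldiphenylsilyloxy)-2-methylbut-3-en-2-ol
Conditions: Me3S+ I−, n-BuLi, THF, −10 °C to rt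
Reagents that add atoms: trimethylsulfonium iodide, C[S+](C)C.[I-]
Why: Dimethylsulfonium methylide opens the epoxide at its CH2 terminus and the resulting sulfonium salt eliminates dimethyl sulfide, a known one-carbon homologation of terminal epoxides to allylic alcohols. The C–O bond at the stereocentre is never broken, so C1 keeps its configuration.

Step 13
Reactants: 15 1,3-dioxoisoindolin-2-yl ester of 14; 18 (R)-1-(tert-butyldiphenylsilyloxy)-2-methylbut-3-en-2-ol (5 equiv, excess recovered)
Product: 19 keto ether 2-[(1S,6S)-6-{[(2R)-1-(tert-butyldiphenylsilyloxy)-2-methylbut-3-en-2-yl]oxy}-2,2,6-trimethyl-3-oxocyclohexyl]ethyl pivalate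
Conditions: 10-phenyl-10H-phenothiazine (0.1 equiv), LiBF4 (0.1 equiv), MeCN, blue LEDs, rt
Reagents that add atoms: none
Why: Decarboxylative etherification by radical–polar crossover: the excited phenothiazine reduces the ester, CO2 and phthalimide anion leave, the phenothiazine radical cation oxidizes the tertiary C13 radical to the cation, and 18 captures it. C13 is set here by the substrate: in the chair with the C8 chain equatorial the axial C9 methyl blocks the syn face, so the alcohol should add anti to it and give the equatorial ether trans to the C7 chain with the C13 methyl axial. The C10 ketone disfavours hydride and methyl shifts toward C8 and C9, and the pivalate oxygen is a poor internal nucleophile.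

Step 14
Reactants: 19 keto ether
Product: 20 axial alcohol (19 with C10–OH cis to the ring oxygen; 1R,8S,10R,13S in target numbering)
Conditions: LiBH(s-Bu)3, THF, −78 °C; then H2O
Reagents that add atoms: none
Why: The bulky hydride attacks the C10 ketone along the equatorial trajectory, as with other 2,2-dimethylcyclohexanones, and should give the axial alcohol; ester, silyl ether and allylic ether are inert at −78 °C.

Step 15
Reactants: 20 axial alcohol
Product: 21 equatorial bromide (C10–Br cis to the C7 chain; 1R,8S,10S,13S)
Conditions: CBr4, PPh3, 2,6-lutidine, toluene, 0 to 60 °C
Reagents that add atoms: carbon tetrabromide, BrC(Br)(Br)Br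
Why: Appel bromination: bromide displaces the axial alkoxyphosphonium group from the rear (SN2, inversion) and gives the equatorial bromide. The same inversion is known for axial hydroxyls flanked by a gem-dimethyl carbon in terpenoid rings, and the lutidine buffer protects the tertiary allylic ether from HBr.

Step 16
Reactants: 21 equatorial bromide
Product: 22 bromo alcohol (21 without the pivaloyl group; free C6–OH)
Conditions: NaOMe (0.5 equiv), MeOH, 40 °C
Reagents that add atoms: none
Why: Base-catalysed transesterification removes the pivalate. The equatorial neopentyl bromide has no anti-periplanar hydrogen and no open backside, so it survives methoxide.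

Step 17
Reactants: 22 bromo alcohol
Product: 23 bromo iodide (C6–I)
Conditions: I2, PPh3, imidazole, CH2Cl2, 0 °C to rt
Reagents that add atoms: iodine, [I][I]
Why: Appel-type iodination of the primary alcohol under buffered, non-ionizing conditions.

Step 18
Reactants: 23 bromo iodide
Product: 24 bromo alkyne (C6–C≡CH; the new carbons are C5 and C4)
Conditions: LiC≡CH·H2NCH2CH2NH2, DMSO, rt
Reagents that add atoms: lithium acetylide–ethylenediamine complex, [Li+].[C-]#C.NCCN
Why: SN2 alkylation of the acetylide by the primary iodide brings in C5 and C4; the hindered secondary bromide cannot compete.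

Step 19
Reactants: 24 bromo alkyne
Product: 26 (E)-iodoalkene (C6–C(CH3)=CH–I), via alkenyldimethylalane 25 (not isolated)
Conditions: Me3Al, Cp2ZrCl2, H2O (1 equiv), CH2Cl2, −20 °C; then I2, THF, −30 to 0 °C
Reagents that add atoms: trimethylaluminium, C[Al](C)C; iodine, [I][I]
Why: Zirconium-catalysed carboalumination (Negishi) adds methyl and aluminium syn across the terminal alkyne with aluminium on the terminal carbon, and iodinolysis with retention gives the (E)-iodoalkene, so the olefin geometry is fixed before ring closure. The ether oxygen between two quaternary carbons is too hindered to be ionized by the aluminium reagent at this temperature.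

Step 20
Reactants: 26 (E)-iodoalkene
Product: 28 bicyclic E-olefin with CH2OSiPh2t-Bu on C1 (rings A and B closed), via B-alkyl-9-borabicyclononane 27 (not isolated)
Conditions: 9-borabicyclo[3.3.1]nonane, THF, rt; then PdCl2(dppf) (0.1 equiv), AsPh3 (0.2 equiv), Cs2CO3, DMF/THF/H2O, 50 °C, slow addition to 0.002 M
Reagents that add atoms: none
Why: B-alkyl Suzuki–Miyaura macrocyclization: the borane adds only to the monosubstituted C1 vinyl group (boron on C3), the iodoalkene adds oxidatively to zerovalent palladium, and base-assisted transmetalation and reductive elimination form C3–C4 with retention of the E geometry. The trans-diequatorial exits at C8 and C13 hold the two arms gauche, high dilution disfavours dimers, and the unactivated C10 bromide does not add to palladium under these conditions.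

Step 21
Reactants: 28 bicyclic E-olefin silyl ether
Product: 29 bicyclic E-olefin with CH2OH on C1
Conditions: Bu4NF, THF, 40 °C
Reagents that add atoms: none
Why: Fluoride cleaves the silyl ether; the ring oxygen now sits in a saturated di-tertiary ether and is inert.

Step 22
Reactants: 29 bicyclic primary alcohol
Product: 30 bicyclic E-olefin with CHO on C1
Conditions: Dess–Martin periodinane, CH2Cl2, rt
Reagents that add atoms: none
Why: Hypervalent-iodine oxidation stops at the aldehyde; C1 is quaternary, so the aldehyde can neither enolize nor epimerize.

Step 23
Reactants: 30 bicyclic aldehyde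
Product: 31 bicyclic diene (C1 vinyl; E-C4=C5)
Conditions: Ph3PCH3Br, KN(SiMe3)2, THF, 0 °C
Reagents that add atoms: methyltriphenylphosphonium bromide, C[P+](c1ccccc1)(c1ccccc1)c1ccccc1.[Br-]
Why: Wittig methylenation restores the C1 vinyl group; the non-stabilized ylide tolerates the hindered equatorial bromide at 0 °C.

Step 24
Reactants: 31 bicyclic diene
Product: 32 target (1R,4S,5S,8S,10S,13S)
Conditions: 1,2:4,5-di-O-isopropylidene-β-L-erythro-2,3-hexodiulo-2,6-pyranose (0.3 equiv), KHSO5 (as 2KHSO5·KHSO4·K2SO4), K2CO3, Bu4NHSO4, MeCN/CH2(OMe)2/aq. Na2B4O7, 0 °C
Reagents that add atoms: potassium peroxymonosulfate, [K+].[O-]S(=O)(=O)OO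
Why: Shi epoxidation: the chiral dioxirane transfers oxygen syn to the electron-rich E-trisubstituted olefin far faster than to the vinyl group, so the trans-epoxide results. The L-series ketone is the one expected to give the (4S,5S) oxide, since the D-series ketone gives (R,R) epoxides from olefins of this substitution pattern.

## Compound list

1 | propane-1,3-diol | OCCCO | starting material
2 | 3-hydroxypropyl pivalate | CC(C)(C)C(=O)OCCCO | intermediate
3 | 3-oxopropyl pivalate | CC(C)(C)C(=O)OCCC=O | intermediate
4 | 3-chlorobutan-2-one (racemic) | CC(Cl)C(C)=O | starting material
5 | (3-oxobutan-2-yl)triphenylphosphonium chloride | CC(=O)C(C)[P+](c1ccccc1)(c1ccccc1)c1ccccc1.[Cl-] | intermediate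
6 | 3-(triphenylphosphoranylidene)butan-2-one | CC(=O)C(C)=P(c1ccccc1)(c1ccccc1)c1ccccc1 | intermediate
7 | (E)-4-methyl-5-oxohex-3-en-1-yl pivalate | CC(=O)/C(C)=C/CCOC(=O)C(C)(C)C | intermediate
8 | lithium dienolate of 7 | [Li+].C=C([O-])/C(C)=C/CCOC(=O)C(C)(C)C | intermediate
9 | (E)-5-(tert-butyldimethylsilyloxy)-4-methylhexa-3,5-dien-1-yl pivalate | C=C(O[Si](C)(C)C(C)(C)C)/C(C)=C/CCOC(=O)C(C)(C)C | intermediate
10 | methacrolein | C=C(C)C=O | starting material
11 | exo cycloadduct, 2-[(1S,6S)-3-(tert-butyldimethylsilyloxy)-6-formyl-2,6-dimethylcyclohex-2-en-1-yl]ethyl pivalate | O=C[C@@]1(C)CCC(O[Si](C)(C)C(C)(C)C)=C(C)[C@@H]1CCOC(=O)C(C)(C)C | intermediate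
12 | siloxycyclopropane aldehyde (CH2 across C9–C10, anti to the C8 chain) | O=C[C@@]1(C)CC[C@@]2(O[Si](C)(C)C(C)(C)C)C[C@@]2(C)[C@@H]1CCOC(=O)C(C)(C)C | intermediate
13 | keto aldehyde, 2-[(1R,6S)-6-formyl-2,2,6-trimethyl-3-oxocyclohexyl]ethyl pivalate | O=C[C@@]1(C)CCC(=O)C(C)(C)[C@@H]1CCOC(=O)C(C)(C)C | intermediate
14 | keto acid, (1S,2S)-1,3,3-trimethyl-4-oxo-2-[2-(pivaloyloxy)ethyl]cyclohexane-1-carboxylic acid | OC(=O)[C@@]1(C)CCC(=O)C(C)(C)[C@@H]1CCOC(=O)C(C)(C)C | intermediate
15 | 1,3-dioxoisoindolin-2-yl ester of 14 | O=C(ON1C(=O)c2ccccc2C1=O)[C@@]3(C)CCC(=O)C(C)(C)[C@@H]3CCOC(=O)C(C)(C)C | intermediate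
16 | (S)-2-methylglycidol | OC[C@@]1(C)CO1 | starting material
17 | (R)-tert-butyl[(2-methyloxiran-2-yl)methoxy]diphenylsilane | CC(C)(C)[Si](OC[C@@]1(C)CO1)(c2ccccc2)c3ccccc3 | intermediate
18 | (R)-1-(tert-butyldiphenylsilyloxy)-2-methylbut-3-en-2-ol | CC(C)(C)[Si](OC[C@@](O)(C)C=C)(c1ccccc1)c2ccccc2 | intermediate
19 | keto ether (1R,8S,13S): C10 ketone, C13–O–C1 ether, C6 pivalate | C=C[C@](C)(CO[Si](c2ccccc2)(c3ccccc3)C(C)(C)C)O[C@@]1(C)CCC(=O)C(C)(C)[C@@H]1CCOC(=O)C(C)(C)C | intermediate
20 | axial alcohol (1R,8S,10R,13S) | C=C[C@](C)(CO[Si](c2ccccc2)(c3ccccc3)C(C)(C)C)O[C@@]1(C)CC[C@@H](O)C(C)(C)[C@@H]1CCOC(=O)C(C)(C)C | intermediate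
21 | equatorial bromide (1R,8S,10S,13S), C6 pivalate | C=C[C@](C)(CO[Si](c2ccccc2)(c3ccccc3)C(C)(C)C)O[C@@]1(C)CC[C@H](Br)C(C)(C)[C@@H]1CCOC(=O)C(C)(C)C | intermediate
22 | bromo alcohol (C6–OH) | C=C[C@](C)(CO[Si](c2ccccc2)(c3ccccc3)C(C)(C)C)O[C@@]1(C)CC[C@H](Br)C(C)(C)[C@@H]1CCO | intermediate
23 | bromo iodide (C6–I) | C=C[C@](C)(CO[Si](c2ccccc2)(c3ccccc3)C(C)(C)C)O[C@@]1(C)CC[C@H](Br)C(C)(C)[C@@H]1CCI | intermediate
24 | bromo alkyne (C6–C≡CH) | C=C[C@](C)(CO[Si](c2ccccc2)(c3ccccc3)C(C)(C)C)O[C@@]1(C)CC[C@H](Br)C(C)(C)[C@@H]1CCC#C | intermediate
25 | (E)-alkenyldimethylalane | C=C[C@](C)(CO[Si](c2ccccc2)(c3ccccc3)C(C)(C)C)O[C@@]1(C)CC[C@H](Br)C(C)(C)[C@@H]1CC/C(C)=C/[Al](C)C | intermediate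
26 | (E)-iodoalkene | C=C[C@](C)(CO[Si](c2ccccc2)(c3ccccc3)C(C)(C)C)O[C@@]1(C)CC[C@H](Br)C(C)(C)[C@@H]1CC/C(C)=C/I | intermediate
27 | B-alkyl-9-borabicyclo[3.3.1]nonane (boron on C3) | C(C[C@](C)(CO[Si](c2ccccc2)(c3ccccc3)C(C)(C)C)O[C@@]1(C)CC[C@H](Br)C(C)(C)[C@@H]1CC/C(C)=C/I)B4C5CCCC4CCC5 | intermediate
28 | bicyclic E-olefin, C1 CH2OSiPh2t-Bu (1R,8S,10S,13S) | CC(C)(C)[Si](OC[C@@]1(C)CC/C=C(C)/CC[C@H]2C(C)(C)[C@@H](Br)CC[C@]2(C)O1)(c3ccccc3)c4ccccc4 | intermediate
29 | bicyclic E-olefin, C1 CH2OH | OC[C@@]1(C)CC/C=C(C)/CC[C@H]2C(C)(C)[C@@H](Br)CC[C@]2(C)O1 | intermediate
30 | bicyclic E-olefin, C1 CHO | O=C[C@@]1(C)CC/C=C(C)/CC[C@H]2C(C)(C)[C@@H](Br)CC[C@]2(C)O1 | intermediate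
31 | bicyclic diene, C1 vinyl, E-C4=C5 | C=C[C@@]1(C)CC/C=C(C)/CC[C@H]2C(C)(C)[C@@H](Br)CC[C@]2(C)O1 | intermediate
32 | CNP0243863.1, (1R,4S,5S,8S,10S,13S) | C=C[C@@]1(C)CC[C@@H]2O[C@@]2(C)CC[C@H]2C(C)(C)[C@@H](Br)CC[C@]2(C)O1 | target

## Step count and least certain steps

Total: 24 steps. Longest linear sequence: 21 steps (steps 1, 2, 4 to 10 and 13 to 24, from 1 to 32); steps 3, 11 and 12 are side branches.

**Step 6 (key step).** What may go wrong: leakage in the enal-face discrimination, or incomplete exo/endo discrimination with this trisubstituted diene. Both lower the optical purity at C8 once C13 is flattened. Protodesilylation of the diene by adventitious acid is a further risk. Fallback (classical resolution in place of sole reliance on catalyst control): it sets out from 14 of insufficient optical purity. The acid is crystallized from ethyl acetate as its 1-phenylethylammonium salt F1 (the amine used as whichever enantiomer brings the (1S,2S) acid out of solution), the less soluble salt is collected and treated with dilute HCl, and the route is rejoined at 14.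

**Step 13.** What may go wrong: proton loss from the C13 cation to ring olefins, or a hydride shift from C8, may outrun capture by the hindered tertiary alcohol. This pairing of two fully substituted partners lies at the edge of the scope of the method. Fallback (anodic two-electron decarboxylation in place of photochemical radical–polar crossover): it sets out from 14, omitting step 10. The free acid is electrolysed at constant current between graphite electrodes with AgPF6, 2,4,6-collidine, Bu4NPF6, 3 Å molecular sieves and 18 (3 equiv) in CH2Cl2 (Hofer–Moest conditions for hindered ethers), and the route is rejoined at 19. No new compound is made (F0).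

**Step 15.** What may go wrong: E2 loss of the axial alkoxyphosphonium group toward C11 and 1,2-migration of the anti-periplanar axial C9 methyl compete with backside attack at the neopentyl carbon. Fallback (activation and displacement separated): it sets out from 20. The alcohol is converted with (CF3SO2)2O and pyridine in CH2Cl2 at −30 °C into the axial triflate F2, which is treated cold with excess LiBr in acetone, so that substitution runs in a medium that does not favour ionization. The route is rejoined at 21.

**Step 20.** What may go wrong: intermolecular coupling to dimers and oligomers, and slow transmetalation of the alkylborane followed by protodeboronation, compete with closure of the ten-membered ring. Fallback (organozinc in place of organoboron): it sets out from 26. Hydroboration as in step 20 and oxidation (NaOH, H2O2) give the primary alcohol F3. I2, PPh3 and imidazole give the alkyl iodide F4. Zinc dust with LiCl in THF inserts selectively into the primary C–I bond to give the alkylzinc iodide F5, and intramolecular Negishi coupling with Pd(PPh3)4 at high dilution rejoins the route at 28.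

**Step 24.** What may go wrong: oxygen transfer to the wrong face, because in a ten-membered E-cycloalkene only the outer face of the olefin is exposed and the ring conformation, not the catalyst, may decide. Fallback (two-step halohydrin route, which places the oxygen on the face opposite to the one an electrophile reaches): it sets out from 31. N-bromosuccinimide in aqueous THF gives the bromohydrin F6 (Br at C4, OH at C5, anti), and K2CO3 in methanol closes the epoxide by displacement at C4 with inversion, rejoining the route at 32.

## Further compounds

F1 | step 6 | 1-phenylethylammonium salt of 14 (one amine enantiomer, its stereocentre left unspecified in the SMILES) | [O-]C(=O)[C@@]1(C)CCC(=O)C(C)(C)[C@@H]1CCOC(=O)C(C)(C)C.CC([NH3+])c2ccccc2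
F0 | step 13 | none | none
F2 | step 15 | axial C10 trifluoromethanesulfonate of 20 | C=C[C@](C)(CO[Si](c2ccccc2)(c3ccccc3)C(C)(C)C)O[C@@]1(C)CC[C@@H](OS(=O)(=O)C(F)(F)F)C(C)(C)[C@@H]1CCOC(=O)C(C)(C)C
F3 | step 20 | C3 primary alcohol from hydroboration–oxidation of 26 | OCC[C@](C)(CO[Si](c2ccccc2)(c3ccccc3)C(C)(C)C)O[C@@]1(C)CC[C@H](Br)C(C)(C)[C@@H]1CC/C(C)=C/I
F4 | step 20 | C3 primary iodide | ICC[C@](C)(CO[Si](c2ccccc2)(c3ccccc3)C(C)(C)C)O[C@@]1(C)CC[C@H](Br)C(C)(C)[C@@H]1CC/C(C)=C/I
F5 | step 20 | C3 alkylzinc iodide | I[Zn]CC[C@](C)(CO[Si](c2ccccc2)(c3ccccc3)C(C)(C)C)O[C@@]1(C)CC[C@H](Br)C(C)(C)[C@@H]1CC/C(C)=C/I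
F6 | step 24 | (4R,5S)-4-bromo-5-hydroxy bromohydrin of 31 | C=C[C@@]1(C)CC[C@@H](Br)[C@](O)(C)CC[C@H]2C(C)(C)[C@@H](Br)CC[C@]2(C)O1
A1 | alternative 1 | (R)-linalool | C=C[C@@](O)(C)CCC=C(C)C
A2 | alternative 1 | bicyclic E-olefin with phenylsulfonyl at C7 and pivalate at C10 | C=C[C@@]1(C)CC/C=C(C)/CC(S(=O)(=O)c3ccccc3)[C@H]2C(C)(C)[C@H](OC(=O)C(C)(C)C)CC[C@]2(C)O1
A3 | alternative 2 | bicyclic Z-olefin with 2-(tert-butyldimethylsilyloxy)ethyl on C1 | CC(C)(C)[Si](C)(C)OCC[C@@]1(C)CC/C=C(C)\CC[C@H]2C(C)(C)[C@@H](Br)CC[C@]2(C)O1
A4 | alternative 3 | bicyclic E-olefin with tert-butyldimethylsilyloxymethyl on C1 | CC(C)(C)[Si](C)(C)OC[C@@]1(C)CC/C=C(C)/CC[C@H]2C(C)(C)[C@@H](Br)CC[C@]2(C)O1
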